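**Retrosynthetic overview**
1. Last ring: the 29-membered ansa ring is closed by a double Stille "stitching" of bis(vinyl iodide) 48 with (Z)-Me3SnCH=CHSnMe3 (bonds C3–C4 and C5–C6, giving the 2Z,4Z,6E-triene). The N-acyl aminochloroquinone comes from a 2,3-dichloro-1,4-dimethoxynaphthalene by (NH4)2Ce(NO3)6 oxidation, NH3 substitution at C2 and N-acylation.
2. Key step: the aryl–C23 ketone bond is made by a photo-Fries 1,3-acyl shift (caged naphthoxyl/acyl radical pair) of naphthyl Z-enoate 37. The C21=C22 bond of 37 comes from an Ando olefination of aldehyde 36 with naphthyl phosphonate 13.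
3. Chain: C10–C11 by nickel-catalysed reductive acylation (alkyl radical from iodide 18 plus thioester 34); C14–C15 (15S) by a catalytic vinylogous Mukaiyama aldol; C16=C17 by cross-metathesis; C18–C20 by Roush crotylation of the Roche aldehyde; C8/C9 from a Sharpless epoxide opened by an alkynylalane.
4. Ring order: ring A (from hydroquinone) exists first, ring B is annulated by Diels–Alder reaction of 2,3-dichlorobenzoquinone with a 2-silyloxydiene and aromatised, ring A is returned to the quinone late, and the macrocycle is formed last.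

Assumption and labels: the SMILES is read as naphthomycin A with 8S,9S,15S,18S,19S,20S, 2Z,4Z,6E,12E,16E and a Z-configured C21=C22 enone. The ansa chain is numbered C1 (amide C=O) to C23 (aryl ketone C=O); the naphthoquinone carries N on position 2, Cl on 3, the acyl group on 5, OH on 6 and CH3 on 7; ring A = quinone ring, ring B = phenol ring. TBS = tert-butyldimethylsilyl, TES = triethylsilyl, TMS = trimethylsilyl.

## Route

**Aromatic part (ring A, then ring B)**

Step 1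
Reactants: 1 hydroquinone
Product: 2 2,3-dichlorobenzene-1,4-diol
Conditions: SO2Cl2 (2.1 equiv), AcOH, rt
Reagents that add atoms: sulfuryl chloride, ClS(Cl)(=O)=O
Why: Electrophilic aromatic chlorination in which the second chlorine enters next to the first (ortho to the other hydroxyl), the known course of the sulfuryl chloride reaction, to give the vicinal dichloride.

Step 2
Reactants: 2 2,3-dichlorobenzene-1,4-diol
Product: 3 2,3-dichloro-1,4-benzoquinone
Conditions: Ag2O, MgSO4, Et2O, rt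
Reagents that add atoms: none
Why: Two-electron oxidation of a hydroquinone to its quinone.

Step 3
Reactants: 4 3-methylbut-3-en-2-one
Product: 5 tert-butyldimethyl[(3-methylbuta-1,3-dien-2-yl)oxy]silane
Conditions: TBSOTf, Et3N, CH2Cl2, 0 °C
Reagents that add atoms: tert-butyldimethylsilyl triflate, CC(C)(C)[Si](C)(C)OS(=O)(=O)C(F)(F)F
Why: Soft enolisation and O-silylation at the methyl group gives the 2-silyloxydiene.

Step 4
Reactants: 3 2,3-dichloro-1,4-benzoquinone; 5 silyloxydiene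
Product: 6 cis-6-(TBS-oxy)-2,3-dichloro-7-methyl-4a,5,8,8a-tetrahydronaphthalene-1,4-dione (racemic)
Conditions: toluene, rt to 40 °C
Reagents that add atoms: none
Why: Diels–Alder reaction at the unchlorinated double bond of the symmetric quinone (no regiochemical issue), with cis ring fusion by suprafacial addition; both stereocentres are erased in step 5.

Step 5
Reactants: 6 Diels–Alder adduct
Product: 8 tert-butyl[(6,7-dichloro-5,8-dimethoxy-3-methyl-1,4-dihydronaphthalen-2-yl)oxy]dimethylsilane, via hydroquinone tautomer 7 (not isolated)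
Conditions: K2CO3, Me2SO4, acetone, reflux, Ar
Reagents that add atoms: dimethyl sulfate, COS(=O)(=O)OC
Why: Base-induced enolisation aromatises ring A and Williamson O-methylation traps the hydroquinone as its dimethyl ether.

Step 6
Reactants: 8 dihydronaphthalene silyl enol ether
Product: 10 6,7-dichloro-5,8-dimethoxy-3-methylnaphthalen-2-ol, via aryl silyl ether 9 (not isolated)
Conditions: DDQ, benzene, rt; then Bu4NF, AcOH, THF, 0 °C
Reagents that add atoms: none
Why: DDQ dehydrogenation of the 1,4-dihydroarene aromatises ring B and fluoride then cleaves the aryl silyl ether.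

Step 7
Reactants: 10 naphthol; 11 2-bromopropanoyl bromide
Product: 12 6,7-dichloro-5,8-dimethoxy-3-methylnaphthalen-2-yl 2-bromopropanoate (racemic)
Conditions: pyridine, CH2Cl2, 0 °C
Reagents that add atoms: none
Why: O-acylation of the naphthol by the acyl bromide; the racemic α-centre is destroyed in step 26.

Step 8
Reactants: 12 bromo ester
Product: 13 6,7-dichloro-5,8-dimethoxy-3-methylnaphthalen-2-yl 2-(diphenoxyphosphoryl)propanoate (racemic)
Conditions: (PhO)2P(O)H, Et3N, CH2Cl2, 0 °C to rt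
Reagents that add atoms: diphenyl phosphite, O=[PH](Oc1ccccc1)Oc1ccccc1
Why: Michaelis–Becker P-alkylation of the diaryl phosphite by the activated α-bromo ester gives the Ando-type phosphonate.

**C6–C10 iodide**

Step 9
Reactants: 14 (E)-but-2-en-1-ol
Product: 15 [(2S,3S)-3-methyloxiran-2-yl]methanol
Conditions: Ti(OiPr)4 (5 mol%), L-(+)-diisopropyl tartrate (6 mol%), t-BuOOH, 4 Å MS, CH2Cl2, −20 °C
Reagents that add atoms: tert-butyl hydroperoxide, CC(C)(C)OO
Why: Sharpless asymmetric epoxidation, in which the L-(+)-tartrate catalyst delivers oxygen to the face giving the (2S,3S)-epoxide; this fixes C9 (retained) and C8 (after inversion in step 10).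

Step 10
Reactants: 15 epoxy alcohol
Product: 16 (2R,3S)-3-methyl-5-(trimethylsilyl)pent-4-yne-1,2-diol
Conditions: Me3SiC≡CH, n-BuLi, toluene, −40 °C; Et2AlCl, 0 °C; then 15, 0 °C to rt; aq. HCl
Reagents that add atoms: (trimethylsilyl)acetylene, C#C[Si](C)(C)C
Why: Alkoxide-directed SN2 opening of the 2,3-epoxy alcohol at C3 by the alkynylalane (inversion) sets 8S next to the retained carbinol, giving the 8,9-syn pair.

Step 11
Reactants: 16 diol
Product: 17 (2R,3S)-1-iodo-3-methyl-5-(trimethylsilyl)pent-4-yn-2-ol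
Conditions: I2, PPh3, imidazole, THF/MeCN, 0 °C
Reagents that add atoms: iodine, II
Why: Appel-type (Garegg–Samuelsson) iodination that is selective for the primary hydroxyl.

Step 12
Reactants: 17 iodohydrin
Product: 18 tert-butyl{[(2R,3S)-1-iodo-3-methyl-5-(trimethylsilyl)pent-4-yn-2-yl]oxy}dimethylsilane
Conditions: TBSOTf, 2,6-lutidine, CH2Cl2, −78 °C
Reagents that add atoms: tert-butyldimethylsilyl triflate, CC(C)(C)[Si](C)(C)OS(=O)(=O)C(F)(F)F
Why: Silylation of the secondary alcohol under non-nucleophilic conditions that do not close the iodohydrin to the epoxide.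

**C11–C14 dienolate**

Step 13
Reactants: 19 tiglic acid
Product: 20 tert-butyl (E)-2-methylbut-2-enoate
Conditions: 2-methylpropene, H2SO4 (cat.), CH2Cl2, rt, sealed tube
Reagents that add atoms: 2-methylpropene, CC(C)=C
Why: Acid-catalysed addition of the carboxylic acid to isobutene gives the tert-butyl ester.

Step 14
Reactants: 20 tert-butyl tiglate
Product: 21 tert-butyl[(1-tert-butoxy-2-methylbuta-1,3-dien-1-yl)oxy]dimethylsilane
Conditions: LiN(i-Pr)2, THF/DMPU, −78 °C; TBSCl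
Reagents that add atoms: tert-butyldimethylsilyl chloride, CC(C)(C)[Si](C)(C)Cl
Why: γ-Deprotonation and O-silylation give the vinylketene silyl acetal needed for the vinylogous aldol (mainly the 1Z isomer; both isomers react alike).

**C4–C5 linchpin**

Step 15
Reactants: 22 acetylene
Product: 23 (Z)-1,2-bis(trimethylstannyl)ethene
Conditions: Me3SnSnMe3, Pd(PPh3)4 (2 mol%), dioxane, 60 °C
Reagents that add atoms: hexamethylditin, C[Sn](C)(C)[Sn](C)(C)C
Why: Palladium-catalysed syn-distannation of the alkyne gives only the Z-distannylethene.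

**Main line**

Step 16
Reactants: 24 methyl (S)-3-hydroxy-2-methylpropanoate
Product: 25 methyl (S)-2-methyl-3-[(triethylsilyl)oxy]propanoate
Conditions: TESCl, imidazole, CH2Cl2, 0 °C
Reagents that add atoms: chlorotriethylsilane, CC[Si](CC)(CC)Cl
Why: Silylation of the primary alcohol; the stereocentre (future C20) is taken from the chiral pool.

Step 17
Reactants: 25 silyl ether ester
Product: 26 (S)-2-methyl-3-[(triethylsilyl)oxy]propanal
Conditions: i-Bu2AlH (1.05 equiv), CH2Cl2, −78 °C; aq. potassium sodium tartrate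
Reagents that add atoms: none
Why: Partial ester reduction through the stable tetrahedral aluminate gives the aldehyde without epimerisation.

Step 18
Reactants: 26 aldehyde
Product: 27 (2S,3S,4S)-2,4-dimethyl-1-[(triethylsilyl)oxy]hex-5-en-3-ol
Conditions: (R,R)-diisopropyl tartrate (E)-crotylboronate, 4 Å MS, toluene, −78 °C; aq. NaOH
Reagents that add atoms: diisopropyl (4R,5R)-2-[(E)-but-2-enyl]-1,3,2-dioxaborolane-4,5-dicarboxylate, C/C=C/CB1O[C@H]([C@@H](O1)C(=O)OC(C)C)C(=O)OC(C)C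
Why: Roush crotylboration through a chair Zimmerman–Traxler transition state, in which the E-crotyl unit gives the 18,19-anti pair and the (R,R)-reagent adds to the Si face in the Felkin-matched sense, giving the 19,20-syn relation (18S,19S).

Step 19
Reactants: 27 homoallylic alcohol
Product: 28 (2S,3S,4S)-3-(TBS-oxy)-2,4-dimethyl-1-(TES-oxy)hex-5-ene
Conditions: TBSOTf, 2,6-lutidine, CH2Cl2, −78 to 0 °C
Reagents that add atoms: tert-butyldimethylsilyl triflate, CC(C)(C)[Si](C)(C)OS(=O)(=O)C(F)(F)F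
Why: Silylation of the hindered secondary alcohol by the silyl triflate.

Step 20
Reactants: 28 alkene; 29 (E)-but-2-enal
Product: 30 (2E,4S,5S,6S)-5-(TBS-oxy)-4,6-dimethyl-7-(TES-oxy)hept-2-enal
Conditions: 29 (5 equiv), RuCl2(=CH-C6H4-2-OiPr)(H2IMes) (second-generation Hoveyda–Grubbs catalyst, 5 mol%), CH2Cl2, 40 °C
Reagents that add atoms: none
Why: Olefin cross-metathesis of the terminal alkene with excess crotonaldehyde gives the E-enal under thermodynamic control, with propene leaving.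

Step 21
Reactants: 30 enal; 21 vinylketene silyl acetal
Product: 31 tert-butyl (2E,5S,6E,8S,9S,10S)-9-(TBS-oxy)-5-hydroxy-2,8,10-trimethyl-11-(TES-oxy)undeca-2,6-dienoate
Conditions: SiCl4 (1.1 equiv), (S,S)-bisphosphoramide catalyst of Denmark (pentamethylene-linked binaphthyldiamine phosphoramide, 5 mol%), i-Pr2NEt (10 mol%), CH2Cl2, −78 °C; aq. NaHCO3
Reagents that add atoms: none
Why: Lewis-base-activated vinylogous Mukaiyama aldol in which the dienolate attacks through its γ-carbon in an open transition state; the catalyst antipode chosen for Si-face attack on the enal sets 15S (catalyst control, the nearest stereocentre being remote) and the C12=C13 bond forms E.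

Step 22
Reactants: 31 hydroxy tert-butyl ester
Product: 33 (2E,5S,6E,8S,9S,10S)-5,9-bis(TBS-oxy)-2,8,10-trimethyl-11-(TES-oxy)undeca-2,6-dienoic acid, via silyl ester 32 (not isolated)
Conditions: TBSOTf (3 equiv), 2,6-lutidine, CH2Cl2, 0 °C to rt; then K2CO3 (cat.), THF/H2O, 0 °C
Reagents that add atoms: tert-butyldimethylsilyl triflate, CC(C)(C)[Si](C)(C)OS(=O)(=O)C(F)(F)F
Why: The silyl triflate silylates the allylic alcohol and converts the tert-butyl ester into the silyl ester (loss of isobutene), which is hydrolysed on mild aqueous work-up.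

Step 23
Reactants: 33 acid
Product: 34 S-(pyridin-2-yl) thioester of acid 33
Conditions: 2,2'-dipyridyl disulfide, PPh3, CH2Cl2, rt
Reagents that add atoms: 2,2'-dipyridyl disulfide, c1ccc(SSc2ccccn2)nc1
Why: Mukaiyama redox condensation gives the activated thioester under neutral conditions.

Step 24
Reactants: 34 thioester; 18 iodide
Product: 35 (3S,4S,7E,10S,11E,13S,14S,15S)-4,10,14-tris(TBS-oxy)-3,7,13,15-tetramethyl-16-(TES-oxy)-1-(trimethylsilyl)hexadeca-7,11-dien-1-yn-6-one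
Conditions: NiCl2(dme) (10 mol%), 4,4'-di-tert-butyl-2,2'-bipyridine (11 mol%), Mn powder (3 equiv), DMA, 0 °C to rt
Reagents that add atoms: none
Why: Nickel-catalysed reductive acyl cross-electrophile coupling, in which the thioester adds oxidatively to low-valent nickel and the primary alkyl radical from 18 is captured by the acylnickel species before reductive elimination; the β-silyloxy radical does not eliminate as an organozinc would, so 9S is carried over intact.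

Step 25
Reactants: 35 ynone
Product: 36 (2R,3S,4S,5E,7S,9E,13S,14S)-3,7,13-tris(TBS-oxy)-2,4,10,14-tetramethyl-11-oxo-16-(trimethylsilyl)hexadeca-5,9-dien-15-ynal
Conditions: (COCl)2, DMSO, CH2Cl2, −78 to −40 °C; Et3N, −78 to 0 °C
Reagents that add atoms: none
Why: Swern oxidation in which the chlorosulfonium salt cleaves and oxidises the primary TES ether directly while the secondary TBS ethers stay (the 2R descriptor is the former 20S centre with changed priorities).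

Step 26
Reactants: 36 aldehyde; 13 naphthyl phosphonate
Product: 37 6,7-dichloro-5,8-dimethoxy-3-methylnaphthalen-2-yl (2Z,4S,5S,6S,7E,9S,11E,15S,16S)-5,9,15-tris(TBS-oxy)-2,4,6,12,16-pentamethyl-13-oxo-18-(trimethylsilyl)octadeca-2,7,11-trien-17-ynoate
Conditions: 13 (1.2 equiv), NaH (1.1 equiv), THF, 0 °C; then 36, −78 to −20 °C
Reagents that add atoms: none
Why: Ando variant of the Horner–Wadsworth–Emmons reaction, in which the diaryl phosphonate eliminates fast and irreversibly from the syn adduct and so gives the Z-trisubstituted enoate (C21=C22), chemoselectively at the aldehyde.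

Step 27
Reactants: 37 naphthyl Z-enoate
Product: 39 (2Z,4S,5S,6S,7E,9S,11E,15S,16S)-5,9,15-tris(TBS-oxy)-1-(6,7-dichloro-2-hydroxy-5,8-dimethoxy-3-methylnaphthalen-1-yl)-2,4,6,12,16-pentamethyl-18-(trimethylsilyl)octadeca-2,7,11-trien-17-yne-1,13-dione, via dienone tautomer 38 (not isolated)
Conditions: hν (300–320 nm, Pyrex), degassed cyclohexane (3 mM), 15 °C, to about 70% conversion
Reagents that add atoms: none
Why: Photo-Fries rearrangement, in which excitation of the naphthyl ester homolyses the ArO–CO bond and the caged naphthoxyl/acyl radical pair recombines at the only open ortho carbon (position 5; the other ortho carbon carries methyl, the para position is the ring fusion) before tautomerisation; the σ-acyl radical should keep the Z geometry, and the hydrogen-bonded product is shielded from further photochemistry by excited-state proton transfer.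

Step 28
Reactants: 39 hydroxyaryl ketone
Product: 40 terminal alkyne (39 without the C-trimethylsilyl group)
Conditions: AgNO3 (20 mol%), MeOH/H2O/CH2Cl2, rt
Reagents that add atoms: none
Why: Silver-catalysed protodesilylation of the alkynylsilane under neutral conditions that leave the O-silyl ethers and the phenol/enone pair untouched.

Step 29
Reactants: 40 terminal alkyne
Product: 42 (E)-vinyl iodide (C6 iodide; 6E), via vinylstannane 41 (not isolated)
Conditions: Bu3SnH, PdCl2(PPh3)2 (5 mol%), THF, 0 °C; then I2, CH2Cl2, 0 °C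
Reagents that add atoms: iodine, II
Why: Palladium-catalysed syn-hydrostannation places tin on the terminal carbon and iododestannylation proceeds with retention, giving the E-vinyl iodide.

Step 30
Reactants: 42 vinyl iodide
Product: 43 2,3-dichloro-6-hydroxy-7-methyl-1,4-naphthoquinone carrying the C6–C23 chain on position 5
Conditions: (NH4)2Ce(NO3)6 (2.5 equiv), MeCN/H2O, 0 °C
Reagents that add atoms: water, O
Why: Oxidative demethylation of the 1,4-dimethoxyarene through its radical cation, with water adding at the two ipso carbons, gives the quinone.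

Step 31
Reactants: 43 dichloroquinone
Product: 44 2-amino-3-chloro-6-hydroxy-7-methyl-1,4-naphthoquinone carrying the C6–C23 chain on position 5
Conditions: NH3 (7 M in MeOH), THF, 0 °C
Reagents that add atoms: ammonia, N
Why: Addition–elimination on the dichloroquinone; the ionised 6-hydroxyl (para-conjugated with the C1 carbonyl) and the 5-acyl group make the C4 carbonyl the more electrophilic one, so ammonia adds at C2 and chloride leaves from there.

Step 32
Reactants: 44 aminochloroquinone; 45 (Z)-3-iodoprop-2-enoic acid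
Product: 48 N-[(Z)-3-iodoacryloyl] derivative of 44 (bis-vinyl iodide), via aminohydroquinone 46 (not isolated), via amidohydroquinone 47 (not isolated)
Conditions: Na2S2O4, EtOAc/H2O; then 45, EDC·HCl, CH2Cl2, 0 °C; then Ag2O, rt
Reagents that add atoms: none
Why: The aminoquinone nitrogen is a poor nucleophile, so the quinone is reduced to the aminohydroquinone, whose aniline nitrogen is acylated by the carbodiimide-activated acid with retention of the Z geometry, and the ring is re-oxidised.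

Step 33
Reactants: 48 bis(vinyl iodide); 23 (Z)-1,2-bis(trimethylstannyl)ethene
Product: 50 tris-TBS ether of naphthomycin A, via stannyl dienamide 49 (not isolated)
Conditions: PdCl2(MeCN)2 (20 mol%), i-Pr2NEt, DMF/THF (1 mM), rt
Reagents that add atoms: none
Why: Double Stille coupling (stitching macrocyclisation), in which the distannane first couples with the more reactive iodoacrylamide and the second coupling closes the ring at C5–C6, both with retention, so the 2Z,4Z,6E-triene results.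

Step 34
Reactants: 50 tris-TBS ether
Product: 51 naphthomycin A (CNP0257532.2)
Conditions: HF·pyridine, pyridine, THF, 0 °C to rt
Reagents that add atoms: none
Why: Fluoride-mediated cleavage of the three secondary silyl ethers under buffered conditions that spare the triene, the quinone and the β-hydroxy ketone.

## Compound list

1 | hydroquinone | Oc1ccc(O)cc1 | starting material
2 | 2,3-dichlorobenzene-1,4-diol | Oc1ccc(O)c(Cl)c1Cl | intermediate
3 | 2,3-dichloro-1,4-benzoquinone | O=C1C=CC(=O)C(Cl)=C1Cl | intermediate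
4 | 3-methylbut-3-en-2-one | CC(=O)C(C)=C | starting material
5 | tert-butyldimethyl[(3-methylbuta-1,3-dien-2-yl)oxy]silane | C=C(C)C(=C)O[Si](C)(C)C(C)(C)C | intermediate
6 | cis-6-(TBS-oxy)-2,3-dichloro-7-methyl-4a,5,8,8a-tetrahydronaphthalene-1,4-dione (racemic) | O=C1C(Cl)=C(Cl)C(=O)[C@H]2CC(O[Si](C)(C)C(C)(C)C)=C(C)C[C@@H]12 | intermediate
7 | 6-(TBS-oxy)-2,3-dichloro-7-methyl-5,8-dihydronaphthalene-1,4-diol | Oc1c(Cl)c(Cl)c(O)c2c1CC(C)=C(O[Si](C)(C)C(C)(C)C)C2 | intermediate (not isolated)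
8 | tert-butyl[(6,7-dichloro-5,8-dimethoxy-3-methyl-1,4-dihydronaphthalen-2-yl)oxy]dimethylsilane | COc1c(Cl)c(Cl)c(OC)c2c1CC(C)=C(O[Si](C)(C)C(C)(C)C)C2 | intermediate
9 | tert-butyl[(6,7-dichloro-5,8-dimethoxy-3-methylnaphthalen-2-yl)oxy]dimethylsilane | COc1c(Cl)c(Cl)c(OC)c2cc(O[Si](C)(C)C(C)(C)C)c(C)cc12 | intermediate (not isolated)
10 | 6,7-dichloro-5,8-dimethoxy-3-methylnaphthalen-2-ol | COc1c(Cl)c(Cl)c(OC)c2cc(O)c(C)cc12 | intermediate
11 | 2-bromopropanoyl bromide (racemic) | CC(Br)C(=O)Br | starting material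
12 | 6,7-dichloro-5,8-dimethoxy-3-methylnaphthalen-2-yl 2-bromopropanoate (racemic) | COc1c(Cl)c(Cl)c(OC)c2cc(OC(=O)C(C)Br)c(C)cc12 | intermediate
13 | 6,7-dichloro-5,8-dimethoxy-3-methylnaphthalen-2-yl 2-(diphenoxyphosphoryl)propanoate (racemic) | COc1c(Cl)c(Cl)c(OC)c2cc(OC(=O)C(C)P(=O)(Oc3ccccc3)Oc3ccccc3)c(C)cc12 | intermediate
14 | (E)-but-2-en-1-ol | C/C=C/CO | starting material
15 | [(2S,3S)-3-methyloxiran-2-yl]methanol | C[C@@H]1O[C@H]1CO | intermediate
16 | (2R,3S)-3-methyl-5-(trimethylsilyl)pent-4-yne-1,2-diol | OC[C@H](O)[C@@H](C)C#C[Si](C)(C)C | intermediate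
17 | (2R,3S)-1-iodo-3-methyl-5-(trimethylsilyl)pent-4-yn-2-ol | IC[C@H](O)[C@@H](C)C#C[Si](C)(C)C | intermediate
18 | tert-butyl{[(2R,3S)-1-iodo-3-methyl-5-(trimethylsilyl)pent-4-yn-2-yl]oxy}dimethylsilane | IC[C@H](O[Si](C)(C)C(C)(C)C)[C@@H](C)C#C[Si](C)(C)C | intermediate
19 | tiglic acid, (E)-2-methylbut-2-enoic acid | C/C=C(\C)C(=O)O | starting material
20 | tert-butyl (E)-2-methylbut-2-enoate | C/C=C(\C)C(=O)OC(C)(C)C | intermediate
21 | tert-butyl[(1-tert-butoxy-2-methylbuta-1,3-dien-1-yl)oxy]dimethylsilane (mainly 1Z, shown) | C=C/C(C)=C(\O[Si](C)(C)C(C)(C)C)OC(C)(C)C | intermediate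
22 | acetylene | C#C | starting material
23 | (Z)-1,2-bis(trimethylstannyl)ethene | C[Sn](C)(C)/C=C\[Sn](C)(C)C | intermediate
24 | methyl (S)-3-hydroxy-2-methylpropanoate | COC(=O)[C@@H](C)CO | starting material
25 | methyl (S)-2-methyl-3-[(triethylsilyl)oxy]propanoate | CC[Si](CC)(CC)OC[C@H](C)C(=O)OC | intermediate
26 | (S)-2-methyl-3-[(triethylsilyl)oxy]propanal | CC[Si](CC)(CC)OC[C@H](C)C=O | intermediate
27 | (2S,3S,4S)-2,4-dimethyl-1-[(triethylsilyl)oxy]hex-5-en-3-ol | CC[Si](CC)(CC)OC[C@H](C)[C@@H](O)[C@@H](C)C=C | intermediate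
28 | (2S,3S,4S)-3-(TBS-oxy)-2,4-dimethyl-1-(TES-oxy)hex-5-ene | CC[Si](CC)(CC)OC[C@H](C)[C@@H](O[Si](C)(C)C(C)(C)C)[C@@H](C)C=C | intermediate
29 | (E)-but-2-enal | C/C=C/C=O | starting material
30 | (2E,4S,5S,6S)-5-(TBS-oxy)-4,6-dimethyl-7-(TES-oxy)hept-2-enal | CC[Si](CC)(CC)OC[C@H](C)[C@@H](O[Si](C)(C)C(C)(C)C)[C@@H](C)/C=C/C=O | intermediate
31 | tert-butyl (2E,5S,6E,8S,9S,10S)-9-(TBS-oxy)-5-hydroxy-2,8,10-trimethyl-11-(TES-oxy)undeca-2,6-dienoate | CC[Si](CC)(CC)OC[C@H](C)[C@@H](O[Si](C)(C)C(C)(C)C)[C@@H](C)/C=C/[C@@H](O)C/C=C(\C)C(=O)OC(C)(C)C | intermediate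
32 | tert-butyldimethylsilyl (2E,5S,6E,8S,9S,10S)-5,9-bis(TBS-oxy)-2,8,10-trimethyl-11-(TES-oxy)undeca-2,6-dienoate | CC[Si](CC)(CC)OC[C@H](C)[C@@H](O[Si](C)(C)C(C)(C)C)[C@@H](C)/C=C/[C@@H](O[Si](C)(C)C(C)(C)C)C/C=C(\C)C(=O)O[Si](C)(C)C(C)(C)C | intermediate (not isolated)
33 | (2E,5S,6E,8S,9S,10S)-5,9-bis(TBS-oxy)-2,8,10-trimethyl-11-(TES-oxy)undeca-2,6-dienoic acid | CC[Si](CC)(CC)OC[C@H](C)[C@@H](O[Si](C)(C)C(C)(C)C)[C@@H](C)/C=C/[C@@H](O[Si](C)(C)C(C)(C)C)C/C=C(\C)C(=O)O | intermediate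
34 | S-(pyridin-2-yl) (2E,5S,6E,8S,9S,10S)-5,9-bis(TBS-oxy)-2,8,10-trimethyl-11-(TES-oxy)undeca-2,6-dienethioate | CC[Si](CC)(CC)OC[C@H](C)[C@@H](O[Si](C)(C)C(C)(C)C)[C@@H](C)/C=C/[C@@H](O[Si](C)(C)C(C)(C)C)C/C=C(\C)C(=O)Sc1ccccn1 | intermediate
35 | (3S,4S,7E,10S,11E,13S,14S,15S)-4,10,14-tris(TBS-oxy)-3,7,13,15-tetramethyl-16-(TES-oxy)-1-(trimethylsilyl)hexadeca-7,11-dien-1-yn-6-one (C6–C21) | CC[Si](CC)(CC)OC[C@H](C)[C@@H](O[Si](C)(C)C(C)(C)C)[C@@H](C)/C=C/[C@@H](O[Si](C)(C)C(C)(C)C)C/C=C(\C)C(=O)C[C@H](O[Si](C)(C)C(C)(C)C)[C@@H](C)C#C[Si](C)(C)C | intermediate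
36 | (2R,3S,4S,5E,7S,9E,13S,14S)-3,7,13-tris(TBS-oxy)-2,4,10,14-tetramethyl-11-oxo-16-(trimethylsilyl)hexadeca-5,9-dien-15-ynal | O=C[C@H](C)[C@@H](O[Si](C)(C)C(C)(C)C)[C@@H](C)/C=C/[C@@H](O[Si](C)(C)C(C)(C)C)C/C=C(\C)C(=O)C[C@H](O[Si](C)(C)C(C)(C)C)[C@@H](C)C#C[Si](C)(C)C | intermediate
37 | 6,7-dichloro-5,8-dimethoxy-3-methylnaphthalen-2-yl (2Z,4S,5S,6S,7E,9S,11E,15S,16S)-5,9,15-tris(TBS-oxy)-2,4,6,12,16-pentamethyl-13-oxo-18-(trimethylsilyl)octadeca-2,7,11-trien-17-ynoate | C/C(C(=O)Oc1cc2c(OC)c(Cl)c(Cl)c(OC)c2cc1C)=C/[C@H](C)[C@@H](O[Si](C)(C)C(C)(C)C)[C@@H](C)/C=C/[C@@H](O[Si](C)(C)C(C)(C)C)C/C=C(\C)C(=O)C[C@H](O[Si](C)(C)C(C)(C)C)[C@@H](C)C#C[Si](C)(C)C | intermediate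
38 | dienone tautomer of 39: the 1-acyl-6,7-dichloro-5,8-dimethoxy-3-methylnaphthalen-2(1H)-one (new sp3 centre undefined) | C/C(C(=O)C1C(=O)C(C)=Cc2c(OC)c(Cl)c(Cl)c(OC)c12)=C/[C@H](C)[C@@H](O[Si](C)(C)C(C)(C)C)[C@@H](C)/C=C/[C@@H](O[Si](C)(C)C(C)(C)C)C/C=C(\C)C(=O)C[C@H](O[Si](C)(C)C(C)(C)C)[C@@H](C)C#C[Si](C)(C)C | intermediate (not isolated)
39 | (2Z,4S,5S,6S,7E,9S,11E,15S,16S)-5,9,15-tris(TBS-oxy)-1-(6,7-dichloro-2-hydroxy-5,8-dimethoxy-3-methylnaphthalen-1-yl)-2,4,6,12,16-pentamethyl-18-(trimethylsilyl)octadeca-2,7,11-trien-17-yne-1,13-dione | C/C(C(=O)c1c(O)c(C)cc2c(OC)c(Cl)c(Cl)c(OC)c12)=C/[C@H](C)[C@@H](O[Si](C)(C)C(C)(C)C)[C@@H](C)/C=C/[C@@H](O[Si](C)(C)C(C)(C)C)C/C=C(\C)C(=O)C[C@H](O[Si](C)(C)C(C)(C)C)[C@@H](C)C#C[Si](C)(C)C | intermediate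
40 | terminal alkyne: 39 with C≡C–H in place of C≡C–SiMe3 | C/C(C(=O)c1c(O)c(C)cc2c(OC)c(Cl)c(Cl)c(OC)c12)=C/[C@H](C)[C@@H](O[Si](C)(C)C(C)(C)C)[C@@H](C)/C=C/[C@@H](O[Si](C)(C)C(C)(C)C)C/C=C(\C)C(=O)C[C@H](O[Si](C)(C)C(C)(C)C)[C@@H](C)C#C | intermediate
41 | (E)-vinylstannane: 40 with (E)-CH=CH–SnBu3 at C7=C6 | C/C(C(=O)c1c(O)c(C)cc2c(OC)c(Cl)c(Cl)c(OC)c12)=C/[C@H](C)[C@@H](O[Si](C)(C)C(C)(C)C)[C@@H](C)/C=C/[C@@H](O[Si](C)(C)C(C)(C)C)C/C=C(\C)C(=O)C[C@H](O[Si](C)(C)C(C)(C)C)[C@@H](C)/C=C/[Sn](CCCC)(CCCC)CCCC | intermediate (not isolated)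
42 | (E)-vinyl iodide: 40 with (E)-CH=CH–I at C7=C6 | C/C(C(=O)c1c(O)c(C)cc2c(OC)c(Cl)c(Cl)c(OC)c12)=C/[C@H](C)[C@@H](O[Si](C)(C)C(C)(C)C)[C@@H](C)/C=C/[C@@H](O[Si](C)(C)C(C)(C)C)C/C=C(\C)C(=O)C[C@H](O[Si](C)(C)C(C)(C)C)[C@@H](C)/C=C/I | intermediate
43 | 5-acyl-2,3-dichloro-6-hydroxy-7-methyl-1,4-naphthoquinone (acyl = C6–C23 chain of 42) | C/C(C(=O)c1c(O)c(C)cc2c1C(=O)C(Cl)=C(Cl)C2=O)=C/[C@H](C)[C@@H](O[Si](C)(C)C(C)(C)C)[C@@H](C)/C=C/[C@@H](O[Si](C)(C)C(C)(C)C)C/C=C(\C)C(=O)C[C@H](O[Si](C)(C)C(C)(C)C)[C@@H](C)/C=C/I | intermediate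
44 | 5-acyl-2-amino-3-chloro-6-hydroxy-7-methyl-1,4-naphthoquinone (same chain) | C/C(C(=O)c1c(O)c(C)cc2c1C(=O)C(Cl)=C(N)C2=O)=C/[C@H](C)[C@@H](O[Si](C)(C)C(C)(C)C)[C@@H](C)/C=C/[C@@H](O[Si](C)(C)C(C)(C)C)C/C=C(\C)C(=O)C[C@H](O[Si](C)(C)C(C)(C)C)[C@@H](C)/C=C/I | intermediate
45 | (Z)-3-iodoprop-2-enoic acid | OC(=O)/C=C\I | starting material
46 | aminohydroquinone: 44 reduced to the 1,4-dihydroxynaphthalene | C/C(C(=O)c1c(O)c(C)cc2c(O)c(N)c(Cl)c(O)c12)=C/[C@H](C)[C@@H](O[Si](C)(C)C(C)(C)C)[C@@H](C)/C=C/[C@@H](O[Si](C)(C)C(C)(C)C)C/C=C(\C)C(=O)C[C@H](O[Si](C)(C)C(C)(C)C)[C@@H](C)/C=C/I | intermediate (not isolated)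
47 | amidohydroquinone: N-[(Z)-3-iodoacryloyl] derivative of 46 | C/C(C(=O)c1c(O)c(C)cc2c(O)c(NC(=O)/C=C\I)c(Cl)c(O)c12)=C/[C@H](C)[C@@H](O[Si](C)(C)C(C)(C)C)[C@@H](C)/C=C/[C@@H](O[Si](C)(C)C(C)(C)C)C/C=C(\C)C(=O)C[C@H](O[Si](C)(C)C(C)(C)C)[C@@H](C)/C=C/I | intermediate (not isolated)
48 | N-[(Z)-3-iodoacryloyl] derivative of 44 (bis-vinyl iodide) | C/C(C(=O)c1c(O)c(C)cc2c1C(=O)C(Cl)=C(NC(=O)/C=C\I)C2=O)=C/[C@H](C)[C@@H](O[Si](C)(C)C(C)(C)C)[C@@H](C)/C=C/[C@@H](O[Si](C)(C)C(C)(C)C)C/C=C(\C)C(=O)C[C@H](O[Si](C)(C)C(C)(C)C)[C@@H](C)/C=C/I | intermediate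
49 | N-[(2Z,4Z)-5-(trimethylstannyl)penta-2,4-dienoyl] derivative of 44 | C/C(C(=O)c1c(O)c(C)cc2c1C(=O)C(Cl)=C(NC(=O)/C=C\C=C/[Sn](C)(C)C)C2=O)=C/[C@H](C)[C@@H](O[Si](C)(C)C(C)(C)C)[C@@H](C)/C=C/[C@@H](O[Si](C)(C)C(C)(C)C)C/C=C(\C)C(=O)C[C@H](O[Si](C)(C)C(C)(C)C)[C@@H](C)/C=C/I | intermediate (not isolated)
50 | 9,15,19-tris-O-TBS naphthomycin A | C/C1=C/[C@H](C)[C@@H](O[Si](C)(C)C(C)(C)C)[C@@H](C)/C=C/[C@@H](O[Si](C)(C)C(C)(C)C)C/C=C(\C)C(=O)C[C@H](O[Si](C)(C)C(C)(C)C)[C@@H](C)/C=C/C=C\C=C/C(=O)NC2=C(Cl)C(=O)c3c(cc(C)c(O)c3C1=O)C2=O | intermediate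
51 | naphthomycin A (CNP0257532.2) | C/C1=C/[C@H](C)[C@@H](O)[C@@H](C)/C=C/[C@@H](O)C/C=C(\C)C(=O)C[C@H](O)[C@@H](C)/C=C/C=C\C=C/C(=O)NC2=C(Cl)C(=O)c3c(cc(C)c(O)c3C1=O)C2=O | target

## Step count and risk

Total: 34 steps. Longest linear sequence: 19 steps (steps 16–34, from (S)-Roche ester 24).

**Step 27 (photo-Fries acyl shift).** Risks are cage escape back to naphthol 10, Z/E scrambling of the enoyl unit and secondary photochemistry of the chain. The fallback sets out from 10 and 36 and comes back at 40; it makes the same bond by a polar Nozaki–Hiyama–Kishi addition. Naphthol 10 is ortho-formylated (MgCl2, Et3N, paraformaldehyde, MeCN, reflux) to 6,7-dichloro-2-hydroxy-5,8-dimethoxy-3-methylnaphthalene-1-carbaldehyde F1 and silylated (TBSCl, imidazole) to 2-(TBS-oxy)-6,7-dichloro-5,8-dimethoxy-3-methylnaphthalene-1-carbaldehyde F2. Aldehyde 36 is treated with the ylide Ph3P=C(I)CH3 (Zhao olefination, −78 °C) to give the (Z)-2-iodoalkene F3. CrCl2 with NiCl2 (cat.) in DMSO adds F3 to F2 (aldehyde-selective, the C11 ketone is untouched) to give the allylic carbinol F4 as an epimer mixture. Dess–Martin oxidation gives the silyl-protected aryl ketone F5, and K2CO3 (cat.) in MeOH at 0 °C removes the aryl TBS and alkynyl TMS groups to rejoin the route at 40.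

**Step 24 (nickel-catalysed radical acylation).** Risks are Giese addition of the radical to the enoyl system, reduction or dimerisation of the iodide, and a sluggish unsaturated thioester. The fallback sets out from 33 and 16 and comes back at 35; it replaces the coupling by an aldol reaction. Acid 33 is converted (MeNHOMe·HCl, EDC·HCl) into the Weinreb amide F6 and with MeMgBr into the methyl ketone F7. Diol 16 is cleaved with NaIO4 to (S)-2-methyl-4-(trimethylsilyl)but-3-ynal F8, which is used at once. The boron enolate of F7 (Ipc2BCl antipode matched with Felkin attack, Et3N, −78 °C) adds to F8 to give the 9S β-hydroxy ketone F9, and TBSOTf/2,6-lutidine gives 35.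

**Step 33 (double Stille macrocyclisation).** Risks are oligomerisation, Z to E isomerisation of the dienyl tin intermediate and interference by the chloroquinone. The fallback sets out from 44, 45 and 23 and comes back at 50; it closes the ring by macrolactamisation instead. Acid 45 is coupled with excess 23 (PdCl2(MeCN)2, DMF) to (2Z,4Z)-5-(trimethylstannyl)penta-2,4-dienoic acid F10. Stille coupling of F10 with vinyl iodide 44 (Pd2(dba)3, AsPh3, DMF) gives the seco amino acid F11. Na2S2O4 reduces it to the aminohydroquinone seco acid F12, 2-chloro-1-methylpyridinium iodide/Et3N at high dilution closes the macrolactam hydroquinone F13, and Ag2O oxidation gives 50.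

## Further compounds

F1 | step 27 | 6,7-dichloro-2-hydroxy-5,8-dimethoxy-3-methylnaphthalene-1-carbaldehyde | COc1c(Cl)c(Cl)c(OC)c2c(C=O)c(O)c(C)cc12
F2 | step 27 | 2-(TBS-oxy)-6,7-dichloro-5,8-dimethoxy-3-methylnaphthalene-1-carbaldehyde | COc1c(Cl)c(Cl)c(OC)c2c(C=O)c(O[Si](C)(C)C(C)(C)C)c(C)cc12
F3 | step 27 | (Z)-2-iodoalkene from 36 (C6–C22, iodine on C22, other centres as in 36) | C/C(I)=C/[C@H](C)[C@@H](O[Si](C)(C)C(C)(C)C)[C@@H](C)/C=C/[C@@H](O[Si](C)(C)C(C)(C)C)C/C=C(\C)C(=O)C[C@H](O[Si](C)(C)C(C)(C)C)[C@@H](C)C#C[Si](C)(C)C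
F4 | step 27 | C23 carbinol from F2 and F3 (epimer mixture at C23) | C/C(C(O)c1c(O[Si](C)(C)C(C)(C)C)c(C)cc2c(OC)c(Cl)c(Cl)c(OC)c12)=C/[C@H](C)[C@@H](O[Si](C)(C)C(C)(C)C)[C@@H](C)/C=C/[C@@H](O[Si](C)(C)C(C)(C)C)C/C=C(\C)C(=O)C[C@H](O[Si](C)(C)C(C)(C)C)[C@@H](C)C#C[Si](C)(C)C
F5 | step 27 | O-TBS ether of 39 | C/C(C(=O)c1c(O[Si](C)(C)C(C)(C)C)c(C)cc2c(OC)c(Cl)c(Cl)c(OC)c12)=C/[C@H](C)[C@@H](O[Si](C)(C)C(C)(C)C)[C@@H](C)/C=C/[C@@H](O[Si](C)(C)C(C)(C)C)C/C=C(\C)C(=O)C[C@H](O[Si](C)(C)C(C)(C)C)[C@@H](C)C#C[Si](C)(C)C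
F6 | step 24 | N-methoxy-N-methylamide of acid 33 | CC[Si](CC)(CC)OC[C@H](C)[C@@H](O[Si](C)(C)C(C)(C)C)[C@@H](C)/C=C/[C@@H](O[Si](C)(C)C(C)(C)C)C/C=C(\C)C(=O)N(C)OC
F7 | step 24 | methyl ketone from F6 (C10–C21) | CC[Si](CC)(CC)OC[C@H](C)[C@@H](O[Si](C)(C)C(C)(C)C)[C@@H](C)/C=C/[C@@H](O[Si](C)(C)C(C)(C)C)C/C=C(\C)C(C)=O
F8 | step 24 | (S)-2-methyl-4-(trimethylsilyl)but-3-ynal | O=C[C@@H](C)C#C[Si](C)(C)C
F9 | step 24 | 9-hydroxy analogue of 35 (free C9 alcohol, 9S) | CC[Si](CC)(CC)OC[C@H](C)[C@@H](O[Si](C)(C)C(C)(C)C)[C@@H](C)/C=C/[C@@H](O[Si](C)(C)C(C)(C)C)C/C=C(\C)C(=O)C[C@H](O)[C@@H](C)C#C[Si](C)(C)C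
F10 | step 33 | (2Z,4Z)-5-(trimethylstannyl)penta-2,4-dienoic acid | OC(=O)/C=C\C=C/[Sn](C)(C)C
F11 | step 33 | seco amino acid (aminochloroquinone with C1 carboxylic acid, 2Z,4Z,6E) | C/C(C(=O)c1c(O)c(C)cc2c1C(=O)C(Cl)=C(N)C2=O)=C/[C@H](C)[C@@H](O[Si](C)(C)C(C)(C)C)[C@@H](C)/C=C/[C@@H](O[Si](C)(C)C(C)(C)C)C/C=C(\C)C(=O)C[C@H](O[Si](C)(C)C(C)(C)C)[C@@H](C)/C=C/C=C\C=C/C(=O)O
F12 | step 33 | aminohydroquinone form of F11 | C/C(C(=O)c1c(O)c(C)cc2c(O)c(N)c(Cl)c(O)c12)=C/[C@H](C)[C@@H](O[Si](C)(C)C(C)(C)C)[C@@H](C)/C=C/[C@@H](O[Si](C)(C)C(C)(C)C)C/C=C(\C)C(=O)C[C@H](O[Si](C)(C)C(C)(C)C)[C@@H](C)/C=C/C=C\C=C/C(=O)O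
F13 | step 33 | hydroquinone form of macrolactam 50 | C/C1=C/[C@H](C)[C@@H](O[Si](C)(C)C(C)(C)C)[C@@H](C)/C=C/[C@@H](O[Si](C)(C)C(C)(C)C)C/C=C(\C)C(=O)C[C@H](O[Si](C)(C)C(C)(C)C)[C@@H](C)/C=C/C=C\C=C/C(=O)Nc2c(Cl)c(O)c3c(cc(C)c(O)c3C1=O)c2O
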